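The pitfall in this flask was to read a charge of 1.00 equiv as one incoming ligand for each starting complex, and then to trim the charge to spare the complex with one exchanged a second exchange.

| flask | starting complex | incoming ligand | remark | time |
|---|---|---|---|---|
| south-west | 0.25 M | 1 equiv | the very flask that is asked about, followed so far |  |
| north-west | 0.38 M | 1 equiv | run made earlier |  |
| flask | 0.25 M | 1.00 equiv |  | 8.0 min |

- south-west (time / s: complex with one exchanged / %, starting complex / %): 12.0: 33.5, 61.6; 30.0: 42.8, 47.2; 60.0: 42.1, 42.9; 90.0: 38.7, 41.9
- north-west (time / min: complex with one exchanged / %, starting complex / %): 1.00: 52.5, 35.6; 3.00: 46.1, 34.6; 5.00: 42.3, 34.1; 8.00: 38.7, 34.7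

(standard deviation of a reading: 0.5 percentage points)

* equivalents of incoming ligand to starting complex, everything else as given, that leave most complex with one exchanged at 8.0 min
* the amount of complex with one exchanged then, in percent of the starting complex charged
* the amount of complex with one exchanged with the amounts as given

So I wrote the balance of the limiting reagent, the incoming ligand. In the south-west run, which is this flask followed up to 90.0 s, the starting complex stalled near 41.9%, so I divided the charge by the fraction consumed:

c = 1 equiv / 58.1% = 1.72 equiv

This ligand cost c is the equivalents of incoming ligand spent per starting complex consumed. My first thought was that the excess over one equivalent simply went into a second exchange, or that the first exchange had reached an equilibrium. But steps that each join a complex and a ligand keep their ratio when the whole charge is scaled, so the cost ought not to have moved with concentration, and the north-west run at 0.38 M said otherwise: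

c = 1 equiv / 65.3% = 1.53 equiv

The stalls differed by 7.2 percentage points against a scatter of 0.5 points, so I took it that some ligand was leaving by a path needing no complex, one that costs more in the dilute flask.

At 0.25 M a charge below c therefore strands starting complex, and that argued for raising the charge. The objection was that c was measured at 1.00 equiv, and that with more ligand the starting complex thins towards the end, so each further ligand should cost more. I committed to a best charge a little above 1.72 equiv.

The forecast, from the same runs, put the best charge lower, at 0.65 equiv with 35% of complex with one exchanged then and 24% as charged, adding “but this is rough”.

The flask gives a best charge of 2.08 equiv, which is 0.360 equiv above c, with 39.6% of complex with one exchanged then and 20.8% as charged.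

    starting complex + incoming ligand → leaving ligand + complex with one exchanged (k = 0.270 /M/s)
    complex with one exchanged + incoming ligand → leaving ligand + complex with two exchanged (k = 0.210 /M/s)
    crystals ⇌ complex with one exchanged, rate k3*(cs3 - [complex with one exchanged]) while solid is left; crystals form when [complex with one exchanged] > cs3 (solubility = 26.0 mM, k = 1.60 /s)
    complex with one exchanged ⇌ isomer of the product (K = 3.20, k = 0.0160 /s)
    incoming ligand → decomposed reagent (k = 0.0270 /s)

In the flask as charged, incoming ligand stood at 0% at 8.00 min with 42% of the starting complex left, which makes the cost 1.72 equiv. The largest single effect on the complex with one exchanged standing in that flask at the asked time is its loss to isomer of the product: the run without that step, both ways, leaves 50.9% against 20.8%. For the neighbouring flask with 0.600 equiv, c gives 65.1% of the starting complex left, and that flask held 62%.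

(All runs were generated by integration with constants of no real substance, and the scatter is random.)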